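The route rests on cutting ring B (cycloheptane C1, C5–C10) at C10–C1. In the perimeter numbering (C1 quaternary methyl carbon, C4 isopropyl carbinol, C5 ring fusion, C6 angelate carbon, C8/C9 epoxide, C10 carbinol) the secondary alcohol C10 lies between the quaternary C1 of cyclopentane ring A and the C8=C9 unit, the imprint of a [2,3]-Wittig shift. Lithiating a dihydropyran at its allylic O–CH2 and letting that carbon add to the cyclopentene should, in one operation, form C10–C1, cleave C6–O, enlarge the six-membered ether to the hydroazulene, set C1 and C10 and leave C5=C6. The precursor is a (2S)-4-methyl-3,6-dihydro-2H-pyran bearing a 2-methylcyclopentenyl group with a silylated isopropyl carbinol.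

Key step: step 9

Remark on numbering: C2, C3 and C7 are the methylenes; β is the face of the C1 methyl and α the opposite face; ring A is C1–C5 and ring B is C1, C5–C10.
Remark on configuration: the dihydropyran carbon C6 must be S, because only then does the ring oxygen lie on the α face of the cyclopentene; the R epimer would give the C1,C10-bis-epimer.
Remark on design: the C4 triethylsilyl ether is installed only after the C6 oxygen is allylated, because a C6 alkoxide beside a C4 silyl ether would invite O-to-O silyl migration.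
Remark on resolution: asymmetric isopropyl addition to this enone has no reliable precedent, so C4 is secured by chromatographic resolution of the first chiral intermediate.

Step 1
Reactants: 1 3-methylcyclopent-2-en-1-one
Product: 3 2-bromo-3-methylcyclopent-2-en-1-one, via dibromoketone 2 (not isolated)
Conditions: Br2, CH2Cl2, 0 °C; then Et3N, 0 °C → rt
Reagents that add atoms: bromine, BrBr
Why: Bromination–dehydrobromination: bromine adds across the enone and triethylamine eliminates HBr from the α,β-dibromide to give the α-bromoenone, with no stereocentre left.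

Step 2
Reactants: 3 2-bromo-3-methylcyclopent-2-en-1-one; 4 isopropylmagnesium chloride
Product: 5 racemic 2-bromo-3-methyl-1-(propan-2-yl)cyclopent-2-en-1-ol
Conditions: iPrMgCl, CeCl3, THF, −78 → 0 °C; then H2O
Reagents that add atoms: isopropylmagnesium chloride (4), CC(C)[Mg]Cl
Why: Cerium-mediated Grignard 1,2-addition (Imamoto conditions) to the enone carbonyl avoids enolisation, reduction and conjugate addition and creates the tertiary carbinol C4 as a racemate.

Step 3
Reactants: 5 racemic 2-bromo-3-methyl-1-(propan-2-yl)cyclopent-2-en-1-ol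
Product: 6 (1R)-2-bromo-3-methyl-1-(propan-2-yl)cyclopent-2-en-1-ol
Conditions: preparative HPLC, amylose tris(3,5-dimethylphenylcarbamate) phase, hexane/i-PrOH, rt
Reagents that add atoms: none
Why: Chromatographic resolution on a polysaccharide carbamate chiral stationary phase separates the enantiomers without touching any bond, and the (R)-enantiomer carries the C4 configuration of the target.

Step 4
Reactants: 6 (1R)-2-bromo-3-methyl-1-(propan-2-yl)cyclopent-2-en-1-ol; 7 N,N-dimethylformamide
Product: 9 (5R)-5-hydroxy-2-methyl-5-(propan-2-yl)cyclopent-1-ene-1-carbaldehyde, via dilithio alkoxide 8 (not isolated)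
Conditions: t-BuLi (3.1 equiv), Et2O, −78 °C; then DMF, −78 → 0 °C; then H2O
Reagents that add atoms: N,N-dimethylformamide (7), CN(C)C=O
Why: O-deprotonation followed by bromine–lithium exchange gives the 2-lithioallyl alkoxide familiar from 2-bromoallylic alcohols, and its Bouveault-type formylation with DMF installs C6 while C4 is untouched.

Step 5
Reactants: 9 (5R)-5-hydroxy-2-methyl-5-(propan-2-yl)cyclopent-1-ene-1-carbaldehyde; 10 2-methylallylmagnesium chloride
Product: 12 (1R)-2-[(1S)-1-hydroxy-3-methylbut-3-en-1-yl]-3-methyl-1-(propan-2-yl)cyclopent-2-en-1-ol, via borinate ester 11 (not isolated)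
Conditions: (−)-Ipc2BOMe (from (+)-α-pinene), 2-methylallylmagnesium chloride, Et2O, −78 °C → rt; then 9, −78 °C; then NaOH, H2O2, 0 °C → rt
Reagents that add atoms: 2-methylallylmagnesium chloride (10), C=C(C)C[Mg]Cl
Why: Brown asymmetric methallylboration: the diisopinocampheyl(2-methylallyl)borane adds through a chair Zimmerman–Traxler transition state to the Si face of the aldehyde under reagent control, setting C6 as S, and any C6 epimer is removable by chromatography.

Step 6
Reactants: 12 (1R)-2-[(1S)-1-hydroxy-3-methylbut-3-en-1-yl]-3-methyl-1-(propan-2-yl)cyclopent-2-en-1-ol; 13 allyl bromide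
Product: 14 (1R)-3-methyl-2-[(1S)-3-methyl-1-(prop-2-en-1-yloxy)but-3-en-1-yl]-1-(propan-2-yl)cyclopent-2-en-1-ol
Conditions: NaH (1.1 equiv), allyl bromide, Bu4NI (cat.), THF, 0 °C → rt
Reagents that add atoms: allyl bromide (13), C=CCBr
Why: Williamson etherification is selective for the secondary C6 alkoxide because the tertiary C4–OH, flanked by isopropyl and a fully substituted neighbour, is far less nucleophilic; no stereocentre is affected.

Step 7
Reactants: 14 (1R)-3-methyl-2-[(1S)-3-methyl-1-(prop-2-en-1-yloxy)but-3-en-1-yl]-1-(propan-2-yl)cyclopent-2-en-1-ol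
Product: 15 triethyl{[(1R)-3-methyl-2-[(1S)-3-methyl-1-(prop-2-en-1-yloxy)but-3-en-1-yl]-1-(propan-2-yl)cyclopent-2-en-1-yl]oxy}silane
Conditions: TESOTf, 2,6-lutidine, CH2Cl2, −78 → 0 °C
Reagents that add atoms: triethylsilyl trifluoromethanesulfonate, CC[Si](CC)(CC)OS(=O)(=O)C(F)(F)F
Why: Silyl triflate silylation with a hindered pyridine base protects the hindered tertiary C4–OH, so that no free hydroxyl can direct or consume the base of the key step.

Step 8
Reactants: 15 triethyl{[(1R)-3-methyl-2-[(1S)-3-methyl-1-(prop-2-en-1-yloxy)but-3-en-1-yl]-1-(propan-2-yl)cyclopent-2-en-1-yl]oxy}silane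
Product: 16 (2S)-4-methyl-2-[(5R)-2-methyl-5-(propan-2-yl)-5-(triethylsilyloxy)cyclopent-1-en-1-yl]-3,6-dihydro-2H-pyran
Conditions: second-generation Grubbs catalyst RuCl2(=CHPh)(PCy3)(H2IMes) (5 mol%), CH2Cl2, 40 °C
Reagents that add atoms: none
Why: Ring-closing metathesis of the allyl and 2-methylallyl olefins closes the six-membered ether with the trisubstituted C8=C9 olefin, the tetrasubstituted cyclopentene being inert to the ruthenium carbene.

Step 9
Reactants: 16 (2S)-4-methyl-2-[(5R)-2-methyl-5-(propan-2-yl)-5-(triethylsilyloxy)cyclopent-1-en-1-yl]-3,6-dihydro-2H-pyran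
Product: 19 (3R,8R,8aS)-6,8a-dimethyl-3-(propan-2-yl)-3-(triethylsilyloxy)-1,2,3,5,8,8a-hexahydroazulen-8-ol, via α-lithio ether 17 (not isolated), via lithium alkoxide 18 (not isolated)
Conditions: s-BuLi, THF, −78 → −40 °C; then H2O, −78 °C
Reagents that add atoms: none
Why: Proposed new method: s-BuLi should remove one of the C10 protons (α to oxygen and allylic to C8=C9) to give α-lithio ether 17, whose carbanion adds suprafacially to C1 of the cyclopentene while the C6–O bond breaks and the π bond moves to C5=C6, a concerted six-electron [2,3]-sigmatropic shift that ends in lithium alkoxide 18 and, after quenching, dienol 19. The closest known reaction type is the [2,3]-Wittig rearrangement of bis-allylic ethers, including the ring contraction of macrocyclic diallyl ethers, whereas here both the carbanion and the oxygen sit inside a six-membered ring and the migration terminus is tetrasubstituted. Ring B closes through the new C10–C1 bond in a five-centre envelope (C10, O, C6, C5, C1) that spans the dihydropyran, a geometry resembling an 8-oxabicyclo[3.2.1]octa-2,6-diene with oxygen as the one-atom bridge, so the six-membered ether becomes the seven-membered carbocycle and the oxygen is left outside the ring on C10. Because the emerging C5=C6 olefin must be cis inside ring B, C7 has to lie syn to C1, and the (S) configuration of C6 then places the bridging oxygen on the α face of the cyclopentene, opposite the C4 silyl ether. C10 therefore bonds to the α face of C1 (methyl ends β) and keeps its oxygen α, so both new stereocentres are dictated by C6, whose own chirality is spent. The step needs lithiation at C10 rather than at the methine C6 and the concerted shift rather than radical [1,2] or [1,4] migrations; the unhindered C10–H bonds, the shielding of C6–H by the fully substituted C4 and the low temperature should secure this.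

Step 10
Reactants: 19 (3R,8R,8aS)-6,8a-dimethyl-3-(propan-2-yl)-3-(triethylsilyloxy)-1,2,3,5,8,8a-hexahydroazulen-8-ol
Product: 20 (1S,4R,8R,9S,10S)-epoxy alcohol, i.e. 19 with an α-epoxide across C8–C9 cis to the C10–OH
Conditions: VO(acac)2 (cat.), t-BuOOH, CH2Cl2, 0 °C → rt
Reagents that add atoms: tert-butyl hydroperoxide, CC(C)(C)OO
Why: Hydroxyl-directed vanadium-catalysed epoxidation delivers oxygen to C8=C9 on the face of the allylic C10–OH (α), giving the cis-epoxy alcohol and setting C8 and C9, while the merely homoallylic C5=C6 olefin reacts much more slowly.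

Step 11
Reactants: 20 (1S,4R,8R,9S,10S)-epoxy alcohol
Product: 21 C4,C10-bis(triethylsilyl) ether of 20 (C5=C6 olefin retained)
Conditions: TESCl, imidazole, DMAP (cat.), DMF, rt
Reagents that add atoms: chlorotriethylsilane, CC[Si](Cl)(CC)CC
Why: Imidazole-promoted silylation (Corey conditions) caps the C10–OH under non-acidic conditions that spare the epoxide, so that only the C6 hydroxyl made next can be acylated.

Step 12
Reactants: 21 C4,C10-bis(triethylsilyl) ether of 20
Product: 23 6-O-deangeloyl-4,10-bis-O-(triethylsilyl) derivative of the target (C6–OH α and C5–H α), via C6 alkylborane 22 (not isolated)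
Conditions: BH3·THF, THF, 0 °C → rt; then NaOH, H2O2, 0 °C
Reagents that add atoms: hydrogen peroxide, OO
Why: Hydroboration–oxidation: borane adds syn across the trisubstituted C5=C6 olefin with boron on the less substituted C6 and from the α face, away from the angular C1 methyl as in steroidal 5-enes, and oxidation with retention gives C5–H α and C6–OH α, hence the trans ring fusion.

Step 13
Reactants: 23 6-O-deangeloyl-4,10-bis-O-(triethylsilyl) derivative of the target; 24 angelic acid
Product: 25 4,10-bis-O-(triethylsilyl) derivative of the target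
Conditions: angelic acid, 2,4,6-trichlorobenzoyl chloride, Et3N, toluene, rt; then 23, 80 °C
Reagents that add atoms: angelic acid (24), C/C=C(/C)C(=O)O
Why: Yamaguchi-type mixed-anhydride esterification acylates the hindered C6–OH through the angelic 2,4,6-trichlorobenzoic anhydride without a nucleophilic catalyst, the established way to keep the (Z)-olefin from isomerising to the tiglate.

Step 14
Reactants: 25 4,10-bis-O-(triethylsilyl) derivative of the target
Product: 26 target
Conditions: TBAF, AcOH, THF, 0 °C → rt
Reagents that add atoms: none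
Why: Fluoride-mediated desilylation buffered with acetic acid removes both triethylsilyl ethers while the angelate, the epoxide and the cis-epoxy alcohol array stay intact.

Compound list
1 | 3-methylcyclopent-2-en-1-one | CC1=CC(=O)CC1 | starting material
2 | 2,3-dibromo-3-methylcyclopentan-1-one (racemic) | CC1(Br)CCC(=O)C1Br | intermediate
3 | 2-bromo-3-methylcyclopent-2-en-1-one | CC1=C(Br)C(=O)CC1 | intermediate
4 | isopropylmagnesium chloride | CC(C)[Mg]Cl | starting material
5 | racemic 2-bromo-3-methyl-1-(propan-2-yl)cyclopent-2-en-1-ol | CC1=C(Br)C(O)(C(C)C)CC1 | intermediate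
6 | (1R)-2-bromo-3-methyl-1-(propan-2-yl)cyclopent-2-en-1-ol | BrC1=C(C)CC[C@@]1(O)C(C)C | intermediate
7 | N,N-dimethylformamide | CN(C)C=O | starting material
8 | lithium (1R)-2-lithio-3-methyl-1-(propan-2-yl)cyclopent-2-en-1-olate | [Li]C1=C(C)CC[C@@]1(O[Li])C(C)C | intermediate
9 | (5R)-5-hydroxy-2-methyl-5-(propan-2-yl)cyclopent-1-ene-1-carbaldehyde | O=CC1=C(C)CC[C@@]1(O)C(C)C | intermediate
10 | 2-methylallylmagnesium chloride | C=C(C)C[Mg]Cl | starting material
11 | diisopinocampheylborinate of the C6 alcohol 12 | C=C(C)C[C@H](OB([C@@H]1C[C@@H]2C[C@H]([C@H]1C)C2(C)C)[C@@H]1C[C@@H]2C[C@H]([C@H]1C)C2(C)C)C1=C(C)CC[C@@]1(O)C(C)C | intermediate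
12 | (1R)-2-[(1S)-1-hydroxy-3-methylbut-3-en-1-yl]-3-methyl-1-(propan-2-yl)cyclopent-2-en-1-ol | C=C(C)C[C@H](O)C1=C(C)CC[C@@]1(O)C(C)C | intermediate
13 | allyl bromide | C=CCBr | starting material
14 | (1R)-3-methyl-2-[(1S)-3-methyl-1-(prop-2-en-1-yloxy)but-3-en-1-yl]-1-(propan-2-yl)cyclopent-2-en-1-ol | C=CCO[C@@H](CC(C)=C)C1=C(C)CC[C@@]1(O)C(C)C | intermediate
15 | triethyl{[(1R)-3-methyl-2-[(1S)-3-methyl-1-(prop-2-en-1-yloxy)but-3-en-1-yl]-1-(propan-2-yl)cyclopent-2-en-1-yl]oxy}silane | C=CCO[C@@H](CC(C)=C)C1=C(C)CC[C@@]1(O[Si](CC)(CC)CC)C(C)C | intermediate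
16 | (2S)-4-methyl-2-[(5R)-2-methyl-5-(propan-2-yl)-5-(triethylsilyloxy)cyclopent-1-en-1-yl]-3,6-dihydro-2H-pyran | CC1=CCO[C@@H](C1)C1=C(C)CC[C@@]1(O[Si](CC)(CC)CC)C(C)C | intermediate
17 | C10-lithio derivative of 16 (lithium on the allylic O–CH, configurationally labile) | CC1=CC([Li])O[C@@H](C1)C1=C(C)CC[C@@]1(O[Si](CC)(CC)CC)C(C)C | intermediate
18 | lithium alkoxide of 19 | CC1=C[C@@H](O[Li])[C@@]2(C)CC[C@@](O[Si](CC)(CC)CC)(C(C)C)C2=CC1 | intermediate
19 | (3R,8R,8aS)-6,8a-dimethyl-3-(propan-2-yl)-3-(triethylsilyloxy)-1,2,3,5,8,8a-hexahydroazulen-8-ol (C5=C6 and C8=C9 olefins, C10–OH α, C1–CH3 β) | CC1=C[C@@H](O)[C@@]2(C)CC[C@@](O[Si](CC)(CC)CC)(C(C)C)C2=CC1 | intermediate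
20 | (1S,4R,8R,9S,10S)-epoxy alcohol: 19 with an α-epoxide across C8–C9, cis to C10–OH | C1C[C@@]2(C)O[C@H]2[C@@H](O)[C@@]2(C)CC[C@@](O[Si](CC)(CC)CC)(C(C)C)C2=1 | intermediate
21 | C4,C10-bis(triethylsilyl) ether of 20 | C1C[C@@]2(C)O[C@H]2[C@@H](O[Si](CC)(CC)CC)[C@@]2(C)CC[C@@](O[Si](CC)(CC)CC)(C(C)C)C2=1 | intermediate
22 | C6 alkylborane from 21 (boron α at C6, hydrogen α at C5) | B[C@H]1C[C@@]2(C)O[C@H]2[C@@H](O[Si](CC)(CC)CC)[C@@]2(C)CC[C@@](O[Si](CC)(CC)CC)(C(C)C)[C@H]12 | intermediate
23 | 6-O-deangeloyl-4,10-bis-O-(triethylsilyl) derivative of the target, (1S,4R,5S,6S,8R,9S,10S) | O[C@H]1C[C@@]2(C)O[C@H]2[C@@H](O[Si](CC)(CC)CC)[C@@]2(C)CC[C@@](O[Si](CC)(CC)CC)(C(C)C)[C@H]12 | intermediate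
24 | angelic acid, (Z)-2-methylbut-2-enoic acid | C/C=C(/C)C(=O)O | starting material
25 | 4,10-bis-O-(triethylsilyl) derivative of the target | C/C=C(/C)C(=O)O[C@H]1C[C@@]2(C)O[C@H]2[C@@H](O[Si](CC)(CC)CC)[C@@]2(C)CC[C@@](O[Si](CC)(CC)CC)(C(C)C)[C@H]12 | intermediate
26 | target | C/C=C(/C)C(=O)O[C@H]1C[C@@]2(C)O[C@H]2[C@@H](O)[C@@]2(C)CC[C@@](O)(C(C)C)[C@H]12 | target

Total step count: 14. Longest linear sequence: 14 steps (from 1 to 26).

Steps most likely to fail

Step 9. The base may attack the wrong α-oxy position, or the lithiated dihydropyran may be diverted into [1,2]/[1,4] migration with ring contraction before the bridged [2,3] geometry is reached. The fallback sets out from the open-chain allyl ether 15 and uses the established [2,3]-Wittig rearrangement of an acyclic bis-allylic ether (s-BuLi, THF, −78 °C). Lithiation at the unsubstituted allyl O–CH2 and shift onto the cyclopentene, with chirality transfer from C6 to C1, should give the open-chain trienol F1 with C7 syn to C1 across C5=C6. That geometry is favoured because the alternative eclipses C7 with the fully substituted C4. Ring-closing metathesis of the C9 vinyl and C8 isopropenyl groups of F1 with the second-generation Grubbs catalyst RuCl2(=CHPh)(PCy3)(H2IMes) then closes ring B and comes back to the route at 19. In this variant the C10 configuration is no longer enforced by a bridge and may require separation of diastereomers.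

Step 12. Borane may approach syn to the angular methyl, because the α face carries the C4 isopropyl group and the C10 silyl ether, or it may reductively open the epoxide. The fallback sets out from 20 and delivers the hydride intramolecularly from the α-oriented C10 oxygen. Chlorodimethylsilane/Et3N should give the C10 hydrodimethylsilyl ether F2. Karstedt catalyst Pt2[(CH2=CHSiMe2)2O]3 should then effect syn intramolecular hydrosilylation, silicon bonding to the less substituted C6 and hydrogen to C5, to give the cyclic siloxane F3. Tamao–Fleming oxidation (H2O2, KF, KHCO3, THF/MeOH) should give the C6,C10-diol F4 with retention. Mixed-anhydride angeloylation as in step 13, at the less hindered C6–OH, should give the 4-O-triethylsilyl angelate F5. TBAF/AcOH as in step 14 then comes back to the route at 26.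

Step 13. The angeloyl unit may isomerise to the (E)-tigloyl geometry during acyl transfer, or the hindered C6–OH may resist acylation. The fallback sets out from 23 and builds the (Z)-olefin on the molecule. Steglich acylation (DCC, DMAP) with 2-[bis(2,2,2-trifluoroethoxy)phosphoryl]propanoic acid should give the phosphonopropionate ester F6. Still–Gennari olefination of F6 with acetaldehyde (KHMDS, 18-crown-6, THF, −78 °C) should form the (Z)-2-methylbut-2-enoate and come back to the route at 25.

Further compounds
F1 | step 9 | (1R)-1-[(1S,2E,3R)-1-methyl-2-(3-methylbut-3-en-1-ylidene)-3-(propan-2-yl)-3-(triethylsilyloxy)cyclopentyl]prop-2-en-1-ol | C=C[C@@H](O)[C@@]1(C)CC[C@@](O[Si](CC)(CC)CC)(C(C)C)/C1=C/CC(C)=C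
F2 | step 12 | C10 O-(dimethylsilyl) ether of 20 | C1C[C@@]2(C)O[C@H]2[C@@H](O[SiH](C)C)[C@@]2(C)CC[C@@](O[Si](CC)(CC)CC)(C(C)C)C2=1
F3 | step 12 | cyclic dimethylsiloxane bridging C6 (Si, α) and the C10 oxygen, C5–H α | C[Si]3(C)[C@H]1C[C@@]2(C)O[C@H]2[C@@H](O3)[C@@]2(C)CC[C@@](O[Si](CC)(CC)CC)(C(C)C)[C@H]12
F4 | step 12 | 6-O-deangeloyl-4-O-(triethylsilyl) derivative of the target (C6,C10-diol) | O[C@H]1C[C@@]2(C)O[C@H]2[C@@H](O)[C@@]2(C)CC[C@@](O[Si](CC)(CC)CC)(C(C)C)[C@H]12
F5 | step 12 | 4-O-(triethylsilyl) derivative of the target | C/C=C(/C)C(=O)O[C@H]1C[C@@]2(C)O[C@H]2[C@@H](O)[C@@]2(C)CC[C@@](O[Si](CC)(CC)CC)(C(C)C)[C@H]12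
F6 | step 13 | C6 2-[bis(2,2,2-trifluoroethoxy)phosphoryl]propanoate of 23 (mixture at the phosphonate carbon) | CC(C(=O)O[C@H]1C[C@@]2(C)O[C@H]2[C@@H](O[Si](CC)(CC)CC)[C@@]2(C)CC[C@@](O[Si](CC)(CC)CC)(C(C)C)[C@H]12)P(=O)(OCC(F)(F)F)OCC(F)(F)F
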